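Substrate, target and side product, counted in substrate units, add up to the charge, since the 1.4 µM of free enzyme can hold hardly any of the 14 mM of substrate. What leaves target therefore stays on the books as side product.

in all of them: free enzyme 1.4 µM
- beta: substrate 14 mM; temperature 37 °C; the very flask that is asked about, followed so far
- alpha: substrate 7 mM; temperature 32 °C; run made earlier
- flask: substrate 14 mM; temperature 37 °C; time 2.0 d

- beta (time / h: target / %): 3.00: 8.0; 5.00: 11.8; 8.00: 14.7; 10.0: 15.8; 15.0: 17.8; 25.0: 19.1; 40.0: 16.9
- alpha (time / min: target / %): 15.0: 1.0; 30.0: 0.6; 50.0: 1.9; 60.0: 1.8; 80.0: 3.2; 90.0: 3.4; 120: 4.9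

(each reading ± 0.5 percentage points)

- teal: at 2.0 d add free enzyme, 100 % of the amount charged, then wait 25 h
- violet: change nothing and wait 25 h more
- ochre: at 2.0 d raise the temperature by 20 K, then wait 25 h
- amber: at 2.0 d take out 90 % of the target then present, then wait 25 h

- percent here means substrate units held: one side product counts as two
- removed target is counted in
- steps thought possible: complex -> spent catalyst; substrate + target -> side product; complex -> free enzyme + target; substrate + free enzyme <-> complex; free enzyme -> unfolded enzyme
- additions bring no volume worth counting

- target, in percent of the substrate first charged, at 2.0 d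
- what to do for the largest gain in target; "none" if nothing gains more than 2 percentage points (teal / violet / ochre / amber / none)
- target present, with what was taken out counted in, in percent of the substrate first charged, after teal
- target present, with what was taken out counted in, in percent of the substrate first charged, after ochre

Which run speaks to the late hours? Beta does, since alpha stops at 120 min with its highest reading, 4.9 %, and shows no decline.

What does beta show? Target reads 19.1 % at 25.0 h and 16.9 % at 40.0 h, a fall of 2.2 percentage points, larger than the scatter of 0.5 points.

How do you carry that forward? With the fraction left, not the fraction made. The tail constant, the natural log of those two readings' ratio over the hours between them, is 0.00816 h⁻¹. Over any wait, the target left is the exponential of minus that constant times the wait.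

Where is it weak? It rests on two readings and is net of making and loss. It is also a pseudo-first-order figure: the possible loss step needs substrate, and the constant treats substrate as standing still. So I trust it over short steps.

And at 2.0 d? The step from the last reading leaves a fraction 0.937, so my reckoning is 15.8 %.

What does it say of the options? Waiting 25 h leaves a fraction 0.815, a cost of 2.9 points, so on my reckoning violet loses target. The constant puts no figure on added enzyme, on removal or on heat, so I name no option from it.

The forecast also reads that “the enzyme dies while target is consumed by substrate”. It gives 15.9 % at 2.0 d against my 15.8 %, chooses teal, and puts teal at 29 % and ochre at 6 %.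

The flask gives 15.8 %, and teal gains 9.6 points, reaching 25.4 %; ochre ends at 2.58 %.

    complex → spent catalyst (k = 5.40 × 10⁻⁵ s⁻¹, Ea = 109 kJ mol⁻¹)
    substrate + target → side product (k = 0.00150 M⁻¹ s⁻¹, Ea = 74.0 kJ mol⁻¹)
    complex → free enzyme + target (k = 0.310 s⁻¹, Ea = 88.0 kJ mol⁻¹)
    substrate + free enzyme ⇌ complex (K = 30.0 M⁻¹, k = 1600 M⁻¹ s⁻¹, Ea = 42.0 kJ mol⁻¹, ΔH = −29.0 kJ mol⁻¹)
    free enzyme → unfolded enzyme (k = 1.00 × 10⁻⁶ s⁻¹, Ea = 277 kJ mol⁻¹)
    (constants at 37 °C)

The flask has not come to rest. Violet costs 2.8 points, and the tail constant, started from 15.8 %, gives 2.9 points. Read at 5.0 d, the same flask holds 9.74 % of target, where the constant gives 8.78 %. At 480 h the constant gives 0.465 %, but target stands at 4.17 %, still falling from its value at 2.0 d, with substrate down from 26.9 % to 1.54 % and side product up from 57.2 % to 94.3 %.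

The runs are simulated for an exercise, noise included.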